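**Plan**

- Cembrane numbering is used: ring carbons C1–C14, C15 is the isopropylidene carbon, ketones at C2 and C9, oxirane C3–C4, E-alkene C7=C8, acetoxy/methyl carbinol C12. The enabling feature is that C1 is the α-carbon of the C2 enone and its partner C15 carries two identical methyls, while C12 carries the two-carbon arm C13–C14, which is the vinyl group of linalool. The 14-membered ring is therefore cut at C14–C1 (alkylborane plus alkenyl bromide).
- Further cuts: C8–C9 (alkenyl iodide plus aldehyde), C1–C2 (bromo-isobutenyl carbenoid plus aldehyde), C5–C6 and C4–CH3 (acetoacetate dianion alkylation, enol phosphate/cuprate).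
- Forward order: the C2–C8 iodo-dienol is built from ethyl acetoacetate and 1-bromobut-2-yne and epoxidised (oxirane ring). The C1/C15 unit is added at C2, the chain is joined at C8–C9 to the C9–C14 aldehyde from (S)-linalool, both carbinols are silylated, the carbocycle is closed at C14–C1, and desilylation/oxidation finishes.
- Stereochemistry: C12 comes from (S)-linalool. C3/C4 come from Sharpless epoxidation (L-(+)-DET) of the E-allylic alcohol, whose geometry is set by the Z-enol phosphate/cuprate sequence. E-C7=C8 comes from syn-hydrozirconation/iodination. C2 and C9 are temporary carbinols erased by the last oxidation.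

Key step: step 13

Remark: (S)-(+)-linalool of high enantiomeric purity is assumed to be commercially available; C12 is never touched after step 9.
Remark: the carbinol centres C2 (step 8) and C9 (step 11) form as epimer mixtures that are carried on unseparated, so their SMILES leave these two centres undefined.

**Route**

Step 1
Reactants: 1 ethyl acetoacetate; 2 1-bromobut-2-yne
Product: 4 ethyl 3-oxooct-6-ynoate, via acetoacetate dianion 3 (not isolated)
Conditions: NaH, THF, 0 °C; n-BuLi, 0 °C; 2, 0 °C to rt; aq. HCl
Reagents that add atoms: none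
Why: γ-Alkylation of the acetoacetate dianion, whose terminal carbanion is the more nucleophilic site and displaces the primary propargylic bromide by SN2, forms C5–C6.

Step 2
Reactants: 4 ethyl 3-oxooct-6-ynoate
Product: 6 ethyl (2Z)-3-[(diethoxyphosphoryl)oxy]oct-2-en-6-ynoate, via sodium enolate 5 (not isolated)
Conditions: NaH, Et2O, 0 °C; ClP(O)(OEt)2, 0 °C to rt
Reagents that add atoms: diethyl chlorophosphate, CCOP(=O)(Cl)OCC
Why: O-Phosphorylation of the chelated sodium enolate of the β-keto ester (enol phosphate formation) should fix the Z geometry with the phosphate cis to the ester.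

Step 3
Reactants: 6 ethyl (2Z)-3-[(diethoxyphosphoryl)oxy]oct-2-en-6-ynoate
Product: 7 ethyl (2E)-3-methyloct-2-en-6-ynoate
Conditions: Me2CuLi (from MeLi, CuI), Et2O, −78 to −45 °C
Reagents that add atoms: lithium dimethylcuprate, [Li+].C[Cu-]C
Why: Addition–elimination of the Gilman cuprate on the β-phosphoryloxy enoate proceeds with retention, so the new C4 methyl should end up cis to the ester and the C3=C4 alkene E, while the internal alkyne is inert.

Step 4
Reactants: 7 ethyl (2E)-3-methyloct-2-en-6-ynoate
Product: 8 (2E)-3-methyloct-2-en-6-yn-1-ol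
Conditions: DIBAL-H (2.5 equiv), CH2Cl2, −78 to 0 °C; aq. Rochelle salt
Reagents that add atoms: none
Why: DIBAL-H 1,2-reduction of the enoate gives the allylic alcohol without touching the alkyne or the alkene geometry.

Step 5
Reactants: 8 (2E)-3-methyloct-2-en-6-yn-1-ol
Product: 10 (2E,6E)-7-iodo-3-methylocta-2,6-dien-1-ol, via alkenylzirconocene 9 (not isolated)
Conditions: Cp2Zr(H)Cl (3 equiv), THF, rt to 50 °C; I2, 0 °C
Reagents that add atoms: iodine, II
Why: Syn-hydrozirconation of the methyl-capped alkyne with excess Schwartz reagent (one equivalent is consumed by the hydroxyl) should equilibrate zirconium onto the methyl-bearing carbon C8, and iodinolysis with retention should give the E-alkenyl iodide.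

Step 6
Reactants: 10 (2E,6E)-7-iodo-3-methylocta-2,6-dien-1-ol
Product: 11 [(2S,3S)-3-[(3E)-4-iodopent-3-en-1-yl]-3-methyloxiran-2-yl]methanol
Conditions: Ti(OiPr)4 (10 mol%), L-(+)-DET (12 mol%), TBHP, 4 Å MS, CH2Cl2, −20 °C
Reagents that add atoms: tert-butyl hydroperoxide, CC(C)(C)OO
Why: Sharpless asymmetric epoxidation of the geraniol-type E-allylic alcohol with L-(+)-tartrate should deliver oxygen to the face that gives the (2S,3S)-epoxy alcohol, which sets C3 and C4 of the target; the remote alkenyl iodide is not an allylic alcohol and is not epoxidised.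

Step 7
Reactants: 11 [(2S,3S)-3-[(3E)-4-iodopent-3-en-1-yl]-3-methyloxiran-2-yl]methanol
Product: 12 (2R,3S)-3-[(3E)-4-iodopent-3-en-1-yl]-3-methyloxirane-2-carbaldehyde
Conditions: Dess–Martin periodinane, NaHCO3, CH2Cl2, 0 °C to rt
Reagents that add atoms: none
Why: Buffered Dess–Martin oxidation of the primary epoxy alcohol gives the epoxy aldehyde, whose oxirane-bound α-carbon does not epimerise.

Step 8
Reactants: 12 (2R,3S)-3-[(3E)-4-iodopent-3-en-1-yl]-3-methyloxirane-2-carbaldehyde; 13 1,1-dibromo-2-methylprop-1-ene
Product: 15 2-bromo-1-[(2S,3S)-3-[(3E)-4-iodopent-3-en-1-yl]-3-methyloxiran-2-yl]-3-methylbut-2-en-1-ol (C2 epimers), via lithium carbenoid 14 (not isolated)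
Conditions: 13, n-BuLi, THF/Et2O/pentane (4:1:1), −110 °C; 12, −110 to −90 °C; AcOH, −90 °C
Reagents that add atoms: none
Why: Bromine–lithium exchange on the gem-dibromoalkene gives an alkylidene carbenoid that is stable below about −100 °C and should add 1,2 to the aldehyde (forming C1–C2 and installing the C1 bromide) faster than it exchanges with the alkenyl iodide; the C2 configuration is irrelevant because C2 is oxidised later.

Step 9
Reactants: 16 (S)-linalool
Product: 17 (S)-linalyl acetate [(3S)-3,7-dimethylocta-1,6-dien-3-yl acetate]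
Conditions: Ac2O, Et3N, DMAP, CH2Cl2, rt
Reagents that add atoms: acetic anhydride, CC(=O)OC(C)=O
Why: DMAP-catalysed acylation of the tertiary allylic alcohol under basic conditions avoids the acid-promoted allylic transposition of linalool and leaves C12 untouched.

Step 10
Reactants: 17 (S)-linalyl acetate
Product: 19 (4S)-4-acetoxy-4-methylhex-5-enal, via ozonide 18 (not isolated)
Conditions: O3, CH2Cl2, −78 °C (Sudan Red 7B end-point); PPh3, −78 °C to rt
Reagents that add atoms: ozone, [O-][O+]=O
Why: Chemoselective ozonolysis with reductive work-up: the electron-rich trisubstituted alkene should react well ahead of the vinyl group deactivated by the allylic acetoxy group, and titration to the dye end-point limits the ozone dose.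

Step 11
Reactants: 15 bromo-iodo epoxy alcohol; 19 (4S)-4-acetoxy-4-methylhex-5-enal
Product: 20 (3S,7E)-10-[(2S,3S)-3-(2-bromo-1-hydroxy-3-methylbut-2-en-1-yl)-2-methyloxiran-2-yl]-6-hydroxy-3,7-dimethyldeca-1,7-dien-3-yl acetate (C2 and C9 epimers)
Conditions: CrCl2 (6 equiv), NiCl2 (1 mol%), DMSO, rt; 19 (1.5 equiv)
Reagents that add atoms: none
Why: Nozaki–Hiyama–Kishi coupling forms C8–C9: nickel should insert into the C–I bond far faster than into the hindered tetrasubstituted C–Br bond, and the alkenylchromium(III) species adds only to the aldehyde with retention of the E geometry, tolerating the acetate, epoxide and free hydroxyl.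

Step 12
Reactants: 20 C2,C9-diol
Product: 21 (3S,7E)-10-[(2S,3S)-3-[2-bromo-3-methyl-1-(triethylsilyloxy)but-2-en-1-yl]-2-methyloxiran-2-yl]-3,7-dimethyl-6-(triethylsilyloxy)deca-1,7-dien-3-yl acetate (C2 and C9 epimers)
Conditions: TESOTf (3 equiv), 2,6-lutidine, CH2Cl2, −78 °C
Reagents that add atoms: triethylsilyl triflate, CC[Si](CC)(CC)OS(=O)(=O)C(F)(F)F
Why: Silyl ether formation with the silyl triflate and a hindered base at low temperature is fast enough for the congested C2 hydroxyl and should spare the epoxide and the tertiary acetate; both hydroxyls must be masked because 9-BBN would otherwise be consumed by them.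

Step 13
Reactants: 21 acyclic bis(triethylsilyl) ether with C1 alkenyl bromide and C13=C14 vinyl group
Product: 23 (3S,4S,7E,12R)-12-acetoxy-3,4-epoxy-2,9-bis(triethylsilyloxy)cembra-1(15),7-diene (C2 and C9 epimers), via B-alkyl-9-BBN 22 (not isolated)
Conditions: 9-BBN (2 equiv), THF, 0 °C to rt; H2O; then syringe-pump addition to Pd(OAc)2 (20 mol%), SPhos (40 mol%), K3PO4 (3 M aq), THF/DMF, 50 °C, final ca. 2 mM
Reagents that add atoms: none
Why: 9-BBN hydroborates only the monosubstituted C13=C14 alkene and places boron on C14; after excess hydride is quenched with water, Pd(0) inserts into the C1–Br bond, the base-activated borate transfers its primary alkyl group, and reductive elimination forms C14–C1. This is a hydroboration/B-alkyl Suzuki–Miyaura macrocyclisation, a known way to close medium and large carbocycles and to couple β,β-disubstituted alkenyl bromides. The 14-membered ring closes by reductive elimination from a 15-membered palladacycle, with C1=C15 left exocyclic to the new ring, and slow addition keeps the borane dilute so that cyclisation should outrun oligomerisation. No stereocentre is formed, and because C15 carries two identical methyl groups there is no alkene geometry to control. Only chemoselectivity is required: 9-BBN strongly prefers the vinyl group over the trisubstituted C7=C8 and tetrasubstituted C1=C15 alkenes, boron sits γ to the acetoxy group so β-elimination is impossible, and aqueous phosphate should leave the tertiary acetate, the epoxide and both silyl ethers intact. The bulky, electron-rich biarylphosphine is chosen because oxidative addition into the hindered C1–Br bond is expected to be the slow event.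

Step 14
Reactants: 23 macrocyclic bis(triethylsilyl) ether
Product: 24 (3S,4S,7E,12R)-12-acetoxy-3,4-epoxycembra-1(15),7-diene-2,9-diol (C2 and C9 epimers)
Conditions: TBAF, AcOH (1:1), THF, 0 °C to rt
Reagents that add atoms: none
Why: Fluoride-mediated desilylation buffered with acetic acid should cleave both secondary triethylsilyl ethers without Payne rearrangement of the liberated epoxy alcohol or acetyl migration.

Step 15
Reactants: 24 macrocyclic C2,C9-diol
Product: 25 (3R,4S,7E,12R)-12-acetoxy-3,4-epoxycembra-1(15),7-diene-2,9-dione (target, CNP0203173.1)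
Conditions: Dess–Martin periodinane (3 equiv), NaHCO3, CH2Cl2, 0 °C to rt
Reagents that add atoms: none
Why: Buffered Dess–Martin oxidation of the two allylic alcohols (C2 also α to the oxirane) should give both enones and converge all epimers to the single target without touching C3, C4 or C12.

**Compound list**

1 | ethyl acetoacetate | CCOC(=O)CC(C)=O | starting material
2 | 1-bromobut-2-yne | CC#CCBr | starting material
3 | ethyl acetoacetate dianion, sodium lithium dienolate (not isolated) | [Na+].[Li+].C=C([O-])C=C([O-])OCC | intermediate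
4 | ethyl 3-oxooct-6-ynoate | CCOC(=O)CC(=O)CCC#CC | intermediate
5 | sodium (Z)-enolate of 4 (not isolated) | [Na+].CCOC(=O)/C=C(\[O-])CCC#CC | intermediate
6 | ethyl (2Z)-3-[(diethoxyphosphoryl)oxy]oct-2-en-6-ynoate | CCOC(=O)/C=C(\OP(=O)(OCC)OCC)CCC#CC | intermediate
7 | ethyl (2E)-3-methyloct-2-en-6-ynoate | CCOC(=O)/C=C(\C)CCC#CC | intermediate
8 | (2E)-3-methyloct-2-en-6-yn-1-ol | OC/C=C(\C)CCC#CC | intermediate
9 | C8-zirconated (E)-alkenylzirconocene chloride of 8 with O-bound zirconocene chloride (not isolated) | C/C(=C\CC/C(C)=C/CO[Zr](Cl)(C1C=CC=C1)C1C=CC=C1)[Zr](Cl)(C1C=CC=C1)C1C=CC=C1 | intermediate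
10 | (2E,6E)-7-iodo-3-methylocta-2,6-dien-1-ol | OC/C=C(\C)CC/C=C(\C)I | intermediate
11 | [(2S,3S)-3-[(3E)-4-iodopent-3-en-1-yl]-3-methyloxiran-2-yl]methanol | I/C(C)=C/CC[C@]1(C)O[C@H]1CO | intermediate
12 | (2R,3S)-3-[(3E)-4-iodopent-3-en-1-yl]-3-methyloxirane-2-carbaldehyde | I/C(C)=C/CC[C@]1(C)O[C@H]1C=O | intermediate
13 | 1,1-dibromo-2-methylprop-1-ene | CC(C)=C(Br)Br | starting material
14 | 1-bromo-1-lithio-2-methylprop-1-ene (not isolated) | CC(C)=C([Li])Br | intermediate
15 | 2-bromo-1-[(2S,3S)-3-[(3E)-4-iodopent-3-en-1-yl]-3-methyloxiran-2-yl]-3-methylbut-2-en-1-ol, C2 epimers | I/C(C)=C/CC[C@]1(C)O[C@H]1C(O)C(Br)=C(C)C | intermediate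
16 | (S)-linalool | C=C[C@@](C)(O)CCC=C(C)C | starting material
17 | (S)-linalyl acetate, (3S)-3,7-dimethylocta-1,6-dien-3-yl acetate | C=C[C@@](C)(OC(C)=O)CCC=C(C)C | intermediate
18 | (3S)-5-(5,5-dimethyl-1,2,4-trioxolan-3-yl)-3-methylpent-1-en-3-yl acetate, ozonide (not isolated) | C=C[C@@](C)(OC(C)=O)CCC1OOC(C)(C)O1 | intermediate
19 | (4S)-4-acetoxy-4-methylhex-5-enal | C=C[C@@](C)(OC(C)=O)CCC=O | intermediate
20 | (3S,7E)-10-[(2S,3S)-3-(2-bromo-1-hydroxy-3-methylbut-2-en-1-yl)-2-methyloxiran-2-yl]-6-hydroxy-3,7-dimethyldeca-1,7-dien-3-yl acetate, C2 and C9 epimers | C=C[C@@](C)(OC(C)=O)CCC(O)/C(C)=C/CC[C@]1(C)O[C@H]1C(O)C(Br)=C(C)C | intermediate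
21 | bis(triethylsilyl) ether of 20 (cyclisation precursor), C2 and C9 epimers | C=C[C@@](C)(OC(C)=O)CCC(O[Si](CC)(CC)CC)/C(C)=C/CC[C@]1(C)O[C@H]1C(O[Si](CC)(CC)CC)C(Br)=C(C)C | intermediate
22 | C14 B-alkyl-9-borabicyclo[3.3.1]nonane from 21 (not isolated) | CC(=O)O[C@](C)(CCB1C2CCCC1CCC2)CCC(O[Si](CC)(CC)CC)/C(C)=C/CC[C@]3(C)O[C@H]3C(O[Si](CC)(CC)CC)C(Br)=C(C)C | intermediate
23 | (3S,4S,7E,12R)-12-acetoxy-3,4-epoxy-2,9-bis(triethylsilyloxy)cembra-1(15),7-diene, C2 and C9 epimers | CC(=O)O[C@@]1(C)CCC(O[Si](CC)(CC)CC)/C(C)=C/CC[C@]2(C)O[C@H]2C(O[Si](CC)(CC)CC)C(=C(C)C)CC1 | intermediate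
24 | (3S,4S,7E,12R)-12-acetoxy-3,4-epoxycembra-1(15),7-diene-2,9-diol, C2 and C9 epimers | CC(=O)O[C@@]1(C)CCC(O)/C(C)=C/CC[C@]2(C)O[C@H]2C(O)C(=C(C)C)CC1 | intermediate
25 | (3R,4S,7E,12R)-12-acetoxy-3,4-epoxycembra-1(15),7-diene-2,9-dione | CC(=O)O[C@@]1(C)CCC(=O)/C(C)=C/CC[C@]2(C)O[C@H]2C(=O)C(=C(C)C)CC1 | target

**Step count**

Total: 15 steps. Longest linear sequence: 13 steps (steps 1–8, then 11–15); the linalool branch contributes steps 9–10.

**Steps most likely to fail**

1. Step 13. Oxidative addition into the hindered tetrasubstituted C1–Br bond may be slower than protodeboronation or β-hydride loss from the alkylpalladium, and intermolecular coupling may compete with ring closure. The fallback sets out from 21 and returns at 23; it keeps the C14–C1 bond but uses an organozinc, which transmetalates without base or water. Hydroboration of 21 with 9-BBN followed by neutral oxidation (H2O2, pH 7 buffer) would give the C14 primary alcohol F1. Appel iodination (I2, PPh3, imidazole) would give the primary iodide F2. Zinc insertion (activated Zn, LiCl, THF) would give the alkylzinc iodide F3, which is not isolated and would be closed by intramolecular Negishi coupling (Pd/SPhos, slow addition) to give 23.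

2. Step 5. Zirconium may not equilibrate completely onto C8, so that the regioisomeric iodide forms alongside 10, and the free hydroxyl may retard hydrometalation. The fallback sets out from 1 and returns at 10; silicon fixes the iodide position instead of hydrometalation. The dianion of 1 would be alkylated with the known allylic iodide (E)-(4-iodobut-2-en-2-yl)trimethylsilane to give ethyl (6E)-3-oxo-7-(trimethylsilyl)oct-6-enoate F4. The enol phosphate/cuprate sequence of steps 2 and 3 would give ethyl (2Z,6E)-3-[(diethoxyphosphoryl)oxy]-7-(trimethylsilyl)octa-2,6-dienoate F5 and then ethyl (2E,6E)-3-methyl-7-(trimethylsilyl)octa-2,6-dienoate F6. Ipso-iododesilylation with NIS (retention; the enoate alkene is too electron-poor to compete) would give ethyl (2E,6E)-7-iodo-3-methylocta-2,6-dienoate F7, and DIBAL-H reduction would give 10.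

3. Step 11. Nickel may also insert into the C1–Br bond, the alkenyl iodide may dimerise reductively, or the free C2 hydroxyl may interfere with the chromium reagent. The fallback sets out from 11 and 19 and returns at 20; the order of bond formation is reversed so that no alkenyl bromide is present during the chromium coupling. NHK coupling of iodide 11 with 19 would give the seco epoxy diol (3S,7E)-6-hydroxy-10-[(2S,3S)-3-(hydroxymethyl)-2-methyloxiran-2-yl]-3,7-dimethyldeca-1,7-dien-3-yl acetate F8. Oxidation selective for the primary hydroxyl (TEMPO, PhI(OAc)2) would give the epoxy aldehyde F9. Addition of excess carbenoid 14 at −110 °C (one equivalent is consumed by the C9 hydroxyl, and the aldehyde reacts ahead of the tertiary acetate) would give 20.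

**Further compounds**

F1 | step 13 | C14 primary alcohol from hydroboration/oxidation of 21 | CC(=O)O[C@](C)(CCO)CCC(O[Si](CC)(CC)CC)/C(C)=C/CC[C@]1(C)O[C@H]1C(O[Si](CC)(CC)CC)C(Br)=C(C)C
F2 | step 13 | C14 primary iodide | CC(=O)O[C@](C)(CCI)CCC(O[Si](CC)(CC)CC)/C(C)=C/CC[C@]1(C)O[C@H]1C(O[Si](CC)(CC)CC)C(Br)=C(C)C
F3 | step 13 | C14 alkylzinc iodide (not isolated) | CC(=O)O[C@](C)(CC[Zn]I)CCC(O[Si](CC)(CC)CC)/C(C)=C/CC[C@]1(C)O[C@H]1C(O[Si](CC)(CC)CC)C(Br)=C(C)C
F4 | step 5 | ethyl (6E)-3-oxo-7-(trimethylsilyl)oct-6-enoate | CCOC(=O)CC(=O)CC/C=C(\C)[Si](C)(C)C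
F5 | step 5 | ethyl (2Z,6E)-3-[(diethoxyphosphoryl)oxy]-7-(trimethylsilyl)octa-2,6-dienoate | CCOC(=O)/C=C(\OP(=O)(OCC)OCC)CC/C=C(\C)[Si](C)(C)C
F6 | step 5 | ethyl (2E,6E)-3-methyl-7-(trimethylsilyl)octa-2,6-dienoate | CCOC(=O)/C=C(\C)CC/C=C(\C)[Si](C)(C)C
F7 | step 5 | ethyl (2E,6E)-7-iodo-3-methylocta-2,6-dienoate | CCOC(=O)/C=C(\C)CC/C=C(\C)I
F8 | step 11 | (3S,7E)-6-hydroxy-10-[(2S,3S)-3-(hydroxymethyl)-2-methyloxiran-2-yl]-3,7-dimethyldeca-1,7-dien-3-yl acetate, C9 epimers | C=C[C@@](C)(OC(C)=O)CCC(O)/C(C)=C/CC[C@]1(C)O[C@H]1CO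
F9 | step 11 | (3S,7E)-10-[(2S,3R)-3-formyl-2-methyloxiran-2-yl]-6-hydroxy-3,7-dimethyldeca-1,7-dien-3-yl acetate, C9 epimers | C=C[C@@](C)(OC(C)=O)CCC(O)/C(C)=C/CC[C@]1(C)O[C@H]1C=O
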